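## Retrosynthetic overview

1. The aryl ether is cut at C11–O (Mitsunobu coupling with isofraxidin, used intact); the 3α-acetate comes from a 3-ketone by bulky-hydride reduction and acetylation.
2. Ring A is closed last, through the C3–C4 bond: hydrogen-atom transfer to an isopropenyl group gives the tertiary C4 radical, which cyclises 6-exo onto a C3 nitrile and delivers the 4,4-dimethyl-3-ketone directly.
3. Enabling feature: C4 is a quaternary gem-dimethyl carbon next to the ring-fusion CH (C5), so it is a masked isopropenyl group; ring B (C5–C10, with the C8 methyl and the C7=C8 alkene) is the ring of (R)-carvone, and C3 sits 1,6 to C4 through C5–C10–C1–C2.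
4. Before that, ring B is elaborated: C10 by two enolate alkylations (methyl, then allyl anti to isopropenyl), and the C9–C11 bond by epoxidation, Wharton transposition and Wittig–Still [2,3] shift, which places CH2O on the α face.
5. Ring order: ring B (from carvone), then ring A (radical cyclisation), then the coumarin is attached.

Key step: step 9

Remark: (R)-(−)-carvone and isofraxidin are taken as commercial; locants follow drimane numbering (ring A = C1–C5 and C10, ring B = C5–C10, C11 = CH2O carbon on C9), α is the face opposite the C10 methyl, and CIP descriptors are given explicitly.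

## Route

Step 1
Reactants: 1 (R)-(−)-carvone
Product: 2 6-methylcarvone (mixture of C6 epimers)
Conditions: LiN(iPr)2, THF, −78 °C; MeI, −78 → 0 °C
Reagents that add atoms: iodomethane, CI
Why: Kinetic α′-deprotonation gives the cross-conjugated lithium enolate, which is methylated by SN2 enolate alkylation; the C6 epimer ratio does not matter because step 2 re-enolises this centre.

Step 2
Reactants: 2 6-methylcarvone
Product: 3 (5S,6S)-6-allyl-6-methylcarvone
Conditions: LiN(iPr)2, THF, −78 °C; allyl bromide, DMPU, −78 → 0 °C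
Reagents that add atoms: allyl bromide, C=CCBr
Why: Enolate C-allylation in which both epimers of 2 converge on one enolate and allyl bromide should enter anti to the neighbouring isopropenyl group, setting the quaternary centre (future C10) with methyl cis and allyl trans to isopropenyl.

Step 3
Reactants: 3 (5S,6S)-6-allyl-6-methylcarvone
Product: 4 7α,8α-epoxy ketone
Conditions: 30% H2O2, NaOH (cat.), MeOH, 0 °C
Reagents that add atoms: hydrogen peroxide, OO
Why: Weitz–Scheffer nucleophilic epoxidation touches only the enone, and hydroperoxide should add axially to the β-carbon anti to the isopropenyl group (as with carvone itself) and away from the axial methyl, giving the α-epoxide.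

Step 4
Reactants: 4 7α,8α-epoxy ketone
Product: 6 allylic alcohol (1R,4R,5S)-2,4-dimethyl-5-(prop-1-en-2-yl)-4-(prop-2-en-1-yl)cyclohex-2-en-1-ol, via epoxy hydrazone 5 (not isolated)
Conditions: N2H4·H2O, AcOH (cat.), MeOH, 0 °C → rt
Reagents that add atoms: none
Why: Wharton transposition, in which the epoxy hydrazone fragments with loss of N2, moving the oxygen to C7 with its α configuration retained and the alkene to C8=C9.

Step 5
Reactants: 6 allylic alcohol
Product: 7 tributylstannylmethyl ether of 6
Conditions: KH, THF, 0 °C; Bu3SnCH2I, 18-crown-6 (cat.), rt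
Reagents that add atoms: (iodomethyl)tributylstannane, CCCC[Sn](CCCC)(CCCC)CI
Why: Williamson etherification of the potassium alkoxide with a primary iodide; no stereocentre is touched.

Step 6
Reactants: 7 tributylstannylmethyl ether
Product: 10 silyl ether tert-butyl{[(1R,5S,6S)-2,6-dimethyl-5-(prop-1-en-2-yl)-6-(prop-2-en-1-yl)cyclohex-2-en-1-yl]methoxy}dimethylsilane, via α-alkoxymethyllithium 8 (not isolated), via lithium alkoxide 9 (not isolated)
Conditions: n-BuLi, THF, −78 °C; then TBSOTf, −78 → 0 °C
Reagents that add atoms: tert-butyldimethylsilyl trifluoromethanesulfonate, CC(C)(C)[Si](C)(C)OS(=O)(=O)C(F)(F)F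
Why: Tin–lithium exchange triggers the Wittig–Still [2,3]-sigmatropic rearrangement, which is suprafacial from the pseudoaxial C7α oxygen, so the CH2O carbon should arrive on the α face of C9 (anti to the axial C10 methyl) while the alkene returns to C7=C8; the alkoxide is silylated in the same flask.

Step 7
Reactants: 10 silyl ether
Product: 11 aldehyde 3-[(1S,2R,6S)-2-{[(tert-butyldimethylsilyl)oxy]methyl}-1,3-dimethyl-6-(prop-1-en-2-yl)cyclohex-3-en-1-yl]propanal
Conditions: PdCl2(PhCN)2 (cat.), CuCl2·2H2O (cat.), AgNO2 (cat.), O2 (1 atm), t-BuOH/MeNO2, rt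
Reagents that add atoms: dioxygen, O=O
Why: Nitrite-modified aldehyde-selective (anti-Markovnikov) Wacker oxidation should react only at the monosubstituted terminal alkene, since divalent palladium does not oxidise the 1,1-disubstituted and trisubstituted alkenes under these conditions and the hydroxyl is masked.

Step 8
Reactants: 11 aldehyde
Product: 13 nitrile 3-[(1S,2R,6S)-2-{[(tert-butyldimethylsilyl)oxy]methyl}-1,3-dimethyl-6-(prop-1-en-2-yl)cyclohex-3-en-1-yl]propanenitrile, via O-phosphinyl aldoxime 12 (not isolated)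
Conditions: Ph2P(O)ONH2, toluene, 85 °C
Reagents that add atoms: O-(diphenylphosphinyl)hydroxylamine, NOP(=O)(c1ccccc1)c1ccccc1
Why: One-pot oximation and thermal elimination of diphenylphosphinic acid converts the aldehyde into the nitrile without base or strong acid that could move an alkene.

Step 9
Reactants: 13 nitrile
Product: 16 (5R,9R,10S)-11-hydroxy-9βH-drim-7-en-3-one, via silyl ketimine 14 (not isolated), via silyl ketone 15 (not isolated)
Conditions: Fe(acac)3 (30 mol %), PhSiH3, degassed EtOH (0.02 M), 60 °C, Ar; then 1 M HCl, THF, rt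
Reagents that add atoms: water, O
Why: An iron hydride formed from Fe(acac)3 and PhSiH3 transfers a hydrogen atom to the terminal CH2 of the isopropenyl group (Markovnikov), the resulting tertiary C4 radical adds to the nitrile carbon C3, the iminyl radical is reduced to the N–H imine, and aqueous HCl then hydrolyses the imine to the C3 ketone and removes the silyl group. The closest known reaction type is the iron-mediated HAT-initiated reductive cyclisation of alkenes onto nitriles and ketones. Ring A is closed in the 6-exo-dig mode through C4–C5–C10–C1–C2–C3. No new stereocentre is formed (C4 becomes the quaternary gem-dimethyl carbon, C3 is trigonal), and the trans ring fusion follows from the preset C5 and C10 configurations because only the conformer with the C5 radical arm and the C10 cyanoethyl arm both equatorial can close. The step needs HAT at the 1,1-disubstituted alkene in preference to the trisubstituted C7=C8 alkene and ring closure faster than reduction of the radical; the higher HAT reactivity of 1,1-disubstituted alkenes, the lack of any other acceptor within reach of C4 and the gem-disubstituted C10 (Thorpe–Ingold effect) should secure this.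

Step 10
Reactants: 16 (5R,9R,10S)-11-hydroxy-9βH-drim-7-en-3-one
Product: 17 (3R,5R,9R,10S)-9βH-drim-7-ene-3,11-diol
Conditions: LiBH(s-Bu)3 (L-Selectride), THF, −78 °C; H2O
Reagents that add atoms: none
Why: The bulky trialkylborohydride should attack the C3 ketone along the equatorial trajectory (axial approach is hindered by the axial hydrogens at C1 and C5), giving the axial 3α alcohol, as in L-Selectride reductions of 4,4-dimethyl-3-keto terpenoids.

Step 11
Reactants: 17 (3R,5R,9R,10S)-9βH-drim-7-ene-3,11-diol; 18 isofraxidin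
Product: 19 7-{[(3R,5R,9R,10S)-3-hydroxy-9βH-drim-7-en-11-yl]oxy}-6,8-dimethoxycoumarin
Conditions: PPh3, DIAD, THF, 0 °C → rt
Reagents that add atoms: none
Why: Mitsunobu etherification, in which the primary C11 alcohol is activated as the alkoxyphosphonium salt and displaced by the acidic phenol, while the axial neopentyl-type 3α alcohol should not react; no stereocentre is involved.

Step 12
Reactants: 19 hydroxy aryl ether
Product: 20 7-{[(3R,5R,9R,10S)-3-acetoxy-9βH-drim-7-en-11-yl]oxy}-6,8-dimethoxycoumarin (target)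
Conditions: Ac2O, DMAP (cat.), pyridine, CH2Cl2, rt
Reagents that add atoms: acetic anhydride, CC(=O)OC(C)=O
Why: DMAP-catalysed acylation of the remaining axial secondary alcohol proceeds with retention and leaves the coumarin and the aryl ether untouched.

## Compound list

1 | (R)-(−)-carvone, (5R)-2-methyl-5-(prop-1-en-2-yl)cyclohex-2-en-1-one | CC1=CC[C@H](CC1=O)C(C)=C | starting material
2 | 6-methylcarvone, (5R,6RS)-2,6-dimethyl-5-(prop-1-en-2-yl)cyclohex-2-en-1-one (C6 epimers, used as the mixture) | CC1=CC[C@H](C(C)C1=O)C(C)=C | intermediate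
3 | (5S,6S)-2,6-dimethyl-5-(prop-1-en-2-yl)-6-(prop-2-en-1-yl)cyclohex-2-en-1-one (allyl trans, methyl cis to isopropenyl) | O=C1C(C)=CC[C@@H](C(C)=C)[C@]1(C)CC=C | intermediate
4 | 1,3-dimethyl-4-(prop-1-en-2-yl)-3-(prop-2-en-1-yl)-7-oxabicyclo[4.1.0]heptan-2-one (7α,8α-epoxide of 3, oxirane oxygen trans to isopropenyl) | O=C1[C@]2(C)O[C@@H]2C[C@@H](C(C)=C)[C@]1(C)CC=C | intermediate
5 | hydrazone of epoxy ketone 4 (not isolated) | NN=C1[C@]2(C)O[C@@H]2C[C@@H](C(C)=C)[C@]1(C)CC=C | intermediate
6 | (1R,4R,5S)-2,4-dimethyl-5-(prop-1-en-2-yl)-4-(prop-2-en-1-yl)cyclohex-2-en-1-ol (7α-OH, C8=C9 alkene) | CC1=C[C@@](C)(CC=C)[C@H](C(C)=C)C[C@H]1O | intermediate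
7 | tributyl({[(1R,4R,5S)-2,4-dimethyl-5-(prop-1-en-2-yl)-4-(prop-2-en-1-yl)cyclohex-2-en-1-yl]oxy}methyl)stannane | CC1=C[C@@](C)(CC=C)[C@H](C(C)=C)C[C@H]1OC[Sn](CCCC)(CCCC)CCCC | intermediate
8 | lithiomethyl ether of 6 (not isolated) | CC1=C[C@@](C)(CC=C)[C@H](C(C)=C)C[C@H]1OC[Li] | intermediate
9 | lithium alkoxide of [(1R,5S,6S)-2,6-dimethyl-5-(prop-1-en-2-yl)-6-(prop-2-en-1-yl)cyclohex-2-en-1-yl]methanol (not isolated) | [Li]OC[C@@H]1C(C)=CC[C@@H](C(C)=C)[C@]1(C)CC=C | intermediate
10 | tert-butyl{[(1R,5S,6S)-2,6-dimethyl-5-(prop-1-en-2-yl)-6-(prop-2-en-1-yl)cyclohex-2-en-1-yl]methoxy}dimethylsilane (CH2O on the α face of C9, C7=C8 alkene) | CC(C)(C)[Si](C)(C)OC[C@@H]1C(C)=CC[C@@H](C(C)=C)[C@]1(C)CC=C | intermediate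
11 | 3-[(1S,2R,6S)-2-{[(tert-butyldimethylsilyl)oxy]methyl}-1,3-dimethyl-6-(prop-1-en-2-yl)cyclohex-3-en-1-yl]propanal | CC(C)(C)[Si](C)(C)OC[C@@H]1C(C)=CC[C@@H](C(C)=C)[C@]1(C)CCC=O | intermediate
12 | O-(diphenylphosphinyl) aldoxime of 11 (not isolated) | CC(C)(C)[Si](C)(C)OC[C@@H]1C(C)=CC[C@@H](C(C)=C)[C@]1(C)CCC=NOP(=O)(c1ccccc1)c1ccccc1 | intermediate
13 | 3-[(1S,2R,6S)-2-{[(tert-butyldimethylsilyl)oxy]methyl}-1,3-dimethyl-6-(prop-1-en-2-yl)cyclohex-3-en-1-yl]propanenitrile | CC(C)(C)[Si](C)(C)OC[C@@H]1C(C)=CC[C@@H](C(C)=C)[C@]1(C)CCC#N | intermediate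
14 | (5R,9R,10S)-11-[(tert-butyldimethylsilyl)oxy]-9βH-drim-7-en-3-imine (N–H ketimine, not isolated) | CC(C)(C)[Si](C)(C)OC[C@@H]1C(C)=CC[C@H]2C(C)(C)C(=N)CC[C@]12C | intermediate
15 | (5R,9R,10S)-11-[(tert-butyldimethylsilyl)oxy]-9βH-drim-7-en-3-one (not isolated) | CC(C)(C)[Si](C)(C)OC[C@@H]1C(C)=CC[C@H]2C(C)(C)C(=O)CC[C@]12C | intermediate
16 | (5R,9R,10S)-11-hydroxy-9βH-drim-7-en-3-one (trans-decalin, CH2OH α) | OC[C@@H]1C(C)=CC[C@H]2C(C)(C)C(=O)CC[C@]12C | intermediate
17 | (3R,5R,9R,10S)-9βH-drim-7-ene-3,11-diol (3α-OH axial) | OC[C@@H]1C(C)=CC[C@H]2C(C)(C)[C@H](O)CC[C@]12C | intermediate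
18 | isofraxidin, 7-hydroxy-6,8-dimethoxy-2H-chromen-2-one | COc1cc2ccc(=O)oc2c(OC)c1O | starting material
19 | 7-{[(3R,5R,9R,10S)-3-hydroxy-9βH-drim-7-en-11-yl]oxy}-6,8-dimethoxy-2H-chromen-2-one | COc1cc2ccc(=O)oc2c(OC)c1OC[C@@H]1C(C)=CC[C@H]2C(C)(C)[C@H](O)CC[C@]12C | intermediate
20 | 7-{[(3R,5R,9R,10S)-3-acetoxy-9βH-drim-7-en-11-yl]oxy}-6,8-dimethoxy-2H-chromen-2-one | COc1cc2ccc(=O)oc2c(OC)c1OC[C@@H]1C(C)=CC[C@H]2C(C)(C)[C@H](OC(C)=O)CC[C@]12C | target

## Count and risks

Total step count: 12. Longest linear sequence: 12 steps from (R)-carvone; isofraxidin enters at step 11.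

**Step 9 (key step).** Ring closure of the tertiary C4 radical onto the nitrile is a slow radical cyclisation and may lose against a second hydrogen-atom transfer, so that the isopropenyl group is only reduced; HAT at the C7=C8 alkene is a second leak. The fallback sets out from aldehyde 11 and uses the aldehyde as the acceptor. The same Fe(acac)3/PhSiH3 system should close ring A by the much faster 6-exo-trig addition of the C4 radical to the C=O carbon (known alkene–carbonyl HAT cyclisation). This gives (5R,9R,10S)-11-[(tert-butyldimethylsilyl)oxy]-9βH-drim-7-en-3-ol F1 as a mixture of C3 epimers. Dess–Martin periodinane (NaHCO3, CH2Cl2) converges both epimers on silyl ketone 15, isolated this time, and 1 M HCl in THF removes the silyl group to rejoin the route at 16.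

**Step 7.** Markovnikov oxidation to the methyl ketone, or palladium-hydride-induced migration of the terminal double bond, may erode the aldehyde. The fallback sets out from 10. Hydroboration with (Sia)2BH (THF, 0 °C), which discriminates the monosubstituted alkene from the 1,1-disubstituted and trisubstituted ones, followed by NaBO3·4H2O should give 3-[(1S,2R,6S)-2-{[(tert-butyldimethylsilyl)oxy]methyl}-1,3-dimethyl-6-(prop-1-en-2-yl)cyclohex-3-en-1-yl]propan-1-ol F2. Dess–Martin oxidation then returns to aldehyde 11.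

**Step 4.** Hydrazone formation at the carbonyl next to the quaternary carbon may be slow, so that hydrazine attacks the epoxide instead and the fragmentation stalls. The fallback avoids the epoxy ketone and sets out from enone 3:
- Luche reduction (NaBH4, CeCl3·7H2O, MeOH, −78 °C) should deliver hydride from the α face and give (1S,5S,6S)-2,6-dimethyl-5-(prop-1-en-2-yl)-6-(prop-2-en-1-yl)cyclohex-2-en-1-ol F3.
- ClCO2Me, pyridine and DMAP convert it into its methyl carbonate F4.
- Borylation with B2pin2 under CuCl/Xantphos/KOt-Bu catalysis proceeds anti-SN2′ and should place boron on the α face of C7 in the allylboronate F5.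
- Heating with paraformaldehyde (toluene, 80 °C; then aqueous NaOH) transfers the allyl group through a closed six-membered transition state, forming the C9–C11 bond on the boron-bearing α face and restoring the C7=C8 alkene in [(1R,5S,6S)-2,6-dimethyl-5-(prop-1-en-2-yl)-6-(prop-2-en-1-yl)cyclohex-2-en-1-yl]methanol F6.
- TBSCl and imidazole (DMF) then give 10, so steps 3–6 are bypassed.

## Further compounds

F1 | step 9 | (5R,9R,10S)-11-[(tert-butyldimethylsilyl)oxy]-9βH-drim-7-en-3-ol (both C3 epimers) | CC(C)(C)[Si](C)(C)OC[C@@H]1C(C)=CC[C@H]2C(C)(C)C(O)CC[C@]12C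
F2 | step 7 | 3-[(1S,2R,6S)-2-{[(tert-butyldimethylsilyl)oxy]methyl}-1,3-dimethyl-6-(prop-1-en-2-yl)cyclohex-3-en-1-yl]propan-1-ol | CC(C)(C)[Si](C)(C)OC[C@@H]1C(C)=CC[C@@H](C(C)=C)[C@]1(C)CCCO
F3 | step 4 | (1S,5S,6S)-2,6-dimethyl-5-(prop-1-en-2-yl)-6-(prop-2-en-1-yl)cyclohex-2-en-1-ol (hydroxyl cis to isopropenyl) | O[C@H]1C(C)=CC[C@@H](C(C)=C)[C@]1(C)CC=C
F4 | step 4 | methyl carbonate of F3 | COC(=O)O[C@H]1C(C)=CC[C@@H](C(C)=C)[C@]1(C)CC=C
F5 | step 4 | 2-[(1R,4R,5S)-2,4-dimethyl-5-(prop-1-en-2-yl)-4-(prop-2-en-1-yl)cyclohex-2-en-1-yl]-4,4,5,5-tetramethyl-1,3,2-dioxaborolane (boron on the α face of C7) | CC1=C[C@@](C)(CC=C)[C@H](C(C)=C)C[C@H]1B2OC(C)(C)C(C)(C)O2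
F6 | step 4 | [(1R,5S,6S)-2,6-dimethyl-5-(prop-1-en-2-yl)-6-(prop-2-en-1-yl)cyclohex-2-en-1-yl]methanol | OC[C@@H]1C(C)=CC[C@@H](C(C)=C)[C@]1(C)CC=C
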